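Decide the reagent charge before the flask is filled: will 1.50 equiv do, or must more go in?

| setting | theta | epsilon | zeta | flask |
|---|---|---|---|---|
| left-handed substrate | 0.20 M | 0.20 M | 0.40 M | 0.20 M |
| right-handed substrate | 0.20 M | 0.20 M | 0.40 M | 0.20 M |
| reagent | 1 equiv | 2.2 equiv | 1.5 equiv | 1.50 equiv |
| catalyst | 0.1 mol% | 0.1 mol% | 0.1 mol% | 0.1 mol% |
| added ligand | 0.24 mM | 0.24 mM | 0.24 mM | 0.24 mM |
| remark | run made earlier | run made earlier | run made earlier |  |
| time |  |  |  | 4.0 h |

| run | time / h | right-handed substrate / % | left-handed substrate / % | left-handed product / % |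
|---|---|---|---|---|
| theta | 0.417 | 46.8 | 2.9 | 39.9 |
| theta | 0.667 | 48.1 | 3.5 | 40.3 |
| theta | 1.33 | 47.5 | 3.5 | 32.5 |
| theta | 2.50 | 46.7 | 2.8 | 27.6 |
| theta | 5.00 | 44.5 | 4.3 | 27.1 |
| epsilon | 1.00 | 10.5 | 0 | 45.8 |
| epsilon | 2.00 | 4.0 | 1.3 | 45.9 |
| epsilon | 3.00 | 2.6 | 0.9 | 47.4 |
| epsilon | 4.00 | 0 | 0.4 | 49.1 |
| epsilon | 5.00 | 2.2 | 0.5 | 48.3 |
| zeta | 0.417 | 26.1 | 0.1 | 47.6 |
| zeta | 0.667 | 25.5 | 0 | 44.6 |
| zeta | 1.33 | 25.2 | 0 | 42.2 |
| zeta | 2.50 | 25.5 | 0 | 40.5 |
| zeta | 5.00 | 25.6 | 0.2 | 38.3 |

(readings scatter by 1 percentage point)

- catalyst is single-handed; left-handed substrate and right-handed substrate are mirror images of each other, charged as a racemate, each of them at the stated concentration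

- whether the excess of right-handed substrate over left-handed substrate among what is left of the two reaches 99% by 4.0 h (no / yes)
- the highest excess of right-handed substrate over left-handed substrate among what is left of the two up to 4.0 h

The reckoning here takes the logarithms of the two mirror-image substrates to fall in fixed proportion. That proportion is the selectivity factor s, the powers of ten lost by left-handed substrate for each power of ten lost by right-handed substrate. Theta at 2.50 h gives, each substrate over its 50% charge:

s = log(2.8% / 50%) ÷ log(46.7% / 50%) = 42.2

This is a rough reading, since the scatter of 1 percentage point sits on a fall of 3.3 points.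

An excess of 99% means [left-handed substrate]/[right-handed substrate] = 0.00503. With x the surviving part of the right-handed substrate, the left-handed part is x raised to s, so:

log x = −2.30 ÷ (42.2 − 1), so x = 0.879, which is 44.0% right-handed substrate left

By this reckoning, a racemate at this s reaches 99% at that line. Theta at 2.50 h read 46.7%, above it, at an excess of 88.7%. Zeta, with 1.5 equiv at 0.40 M, read 25.5% at 2.50 h, below it. There the left-handed part reckons to −12.3 in powers of ten. Epsilon, at the flask's concentration but with 2.2 equiv, read 10.5% at 1.00 h. So the charge stays at 1.50 equiv.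

The forecast says yes, with a top of 99.6% (from 98.5% to 100%): “With selectivity of about 40, the calculated left-handed residue is negligible.” It allows a left-handed floor of about 0.1% that the reckoning here does not.

The flask gives yes, with a top of 100%.

reagent + catalyst + right-handed substrate → catalyst + right-handed product (k = 2600 L² mol⁻² min⁻¹); reagent + catalyst + left-handed substrate → catalyst + left-handed product (k = 93000 L² mol⁻² min⁻¹); catalyst + added ligand ⇌ idle complex, settled at all times (K = 12000 L mol⁻¹); left-handed product ⇌ right-handed product (k = 0.00560 min⁻¹) The flask passed 99% after 0.114 h with 42.9% right-handed substrate left, beside the line of 44.0% reckoned from s, and its right-handed substrate stood at 25.1% after 4.00 h. Zeta's first reading, at 0.417 h, was 26.1% right-handed substrate, below that line, with 0.1% left-handed substrate.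

The runs were computed for substances that don't exist; the scatter is artificial.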